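# Proposed synthesis of CNP0154047.1 (38) by aryne ring expansion of a 2-indanone

## The problem

Compound 38 is built on a central benzene (ring A) that is substituted at every position but one: it is fused to two trans-2,3-diaryl-2,3-dihydrofurans and, through a CH2–CH(aryl) bridge and the resorcinol ring B, to a seven-membered carbocycle. Labels used throughout: the ring A carbons are called Z1 to Z6, where Z1 and Z3 carry the furan oxygens, Z2 the hydrogen, Z4 the methine Cc, Z5 the ring CH2 (Ca) and Z6 the methine Ce; Cb is the CH(2,4-dihydroxyphenyl) carbon bonded to B1, Cc is bonded to B6, Cd and Cf are the O–CH(4-hydroxyphenyl) carbons of the inner (Cc–Cd) and outer (Ce–Cf) furans, and B2 and B4 carry the ring B oxygens. All five stereocentres are R and fall into two groups that ring A insulates from each other: Cc can control Cd (trans closure) and Cb (the fused furan folds the tetracycle and differentiates the two faces at Cb), and Ce can control Cf, but neither group can control the other, so each needs its own absolute control. The two furans have the same local sense of chirality, so one catalyst antipode can serve both. The benzylic C–O bonds of the dihydrofurans, the doubly benzylic methines and the eight phenols (air-sensitive when free, and spread over four rings that compete with ring A for any electrophile) do not survive rough treatment, and the two ring A oxygens must be unmasked selectively among ten. A cation at Cd lying over an electron-rich Ca=Cb double bond would close across the ring, so the state of Cb while the inner furan closes needs care. The feature that opens the key step is that B6 and B1 are neighbours on ring B, with B1 ortho to an oxygen and B6 meta to both, while Cc and Ca sit on the neighbouring carbons Z4 and Z5: Cc–(C=O)–Ca on ring A is a 2-indanone, and a 3,5-dialkoxybenzyne inserted into its C1–C2 bond delivers ring B in exactly this orientation and leaves Cc enolisable for a later dynamic resolution.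

## Retrosynthesis

**38 ⇒ 37.** Only the eight O–CH3 bonds are cut. Methyl ethers are the one phenol mask that survives every step of the route; the ring A oxygens are already ring ethers in 37. The forward step must cleave eight ethers without losing the benzylic C–O bonds, or must let them re-close to the trans isomers.

**37 ⇒ 35 ⇒ 34 ⇒ 29 + 33.** The outer furan is opened at O–Cf, then the Z6–Ce bond is cut, giving aryl bromide 29 and deoxybenzoin 33. Cutting here, and not building the furan by a late electrophilic substitution, is dictated by ring A: Z6 is the more hindered of its two free positions and competes with three other electron-rich rings. The position is therefore marked by a bromine placed on the first ring A intermediate (3). Ketone 33 brings 17 carbons and both aryl groups in one piece, and its α-carbon becomes an enolisable Ce, so a single catalytic reduction (34 to 35) can fix Ce; Cf then follows on acid closure. The forward steps ask for a palladium coupling at a doubly ortho-substituted bromide and for catalyst control far from the existing centres.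

**29 ⇒ 28 ⇒ 26 + 27.** The Cb–aryl bond is cut to the ring alkene 26 and 1,3-dimethoxybenzene (27). The neighbouring cut (aryl already on Cb, hydrogen added last) would deliver hydrogen to the open convex face and leave the aryl on the concave face, the wrong epimer. With the arene as the nucleophile the same facial bias gives the right one. The forward step needs protonation at Ca only (the ring B methoxy groups stabilise the Cb cation, ring A does not stabilise one at Ca), attack of 27 through C4, and survival of the inner furan.

**26 ⇒ 25 ⇒ 23 ⇒ 22 ⇒ 18 (through 19, 21 and Grignard reagent 20).** The inner furan is opened at O–Cd and the Cd–aryl bond is cut back to the ester of 18. In ketone 22 Cc is the only stereocentre and is labile, so the reduction to 23 is a true dynamic kinetic resolution and sets the absolute configuration of the whole inner group. Cb is carried as an enol triflate. A ketone would compete in the reductions, and an electron-rich alkene would trap the Cd cation across the ring. The triflate is inert to both and can later be turned into either polarity at Cb (26, or the fallback for step 18).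

**18 ⇒ 17.** Enol triflate from the ring ketone; the ketone has α-hydrogens only on Ca.

**17 ⇒ 8 + 14 (key step).** The B6–Cc and B1–Cb bonds are cut, which removes ring B and contracts the seven-membered ring to the indanone 8. No other cut forms a bond to B6, which is meta to both ring B oxygens and out of reach of Friedel–Crafts chemistry, together with an acyl bond at B1. Precursor 8 has one ring and no fixed stereocentre; 14 is a three-step aryne precursor. The forward reaction has to control only the regiochemistry of aryne capture.

**8 ⇒ 7 ⇒ 6 ⇒ 4 ⇒ 3 ⇒ 2 ⇒ 1.** The Z4–C1 bond is cut (carbenoid aromatic substitution), then the diazo group, the malonate carbons, the bromine and the acetals are removed, back to methyl 3,5-dihydroxyphenylacetate (1). The bromine also blocks one of the two ortho positions, so the carbenoid has a single site.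

**14 ⇒ 11 ⇒ 10 ⇒ 9 and 33 ⇒ 30 + 31.** The aryne precursor comes from 3,5-dimethoxyphenol (9) by bromination, silylation and silyl migration/triflation; the deoxybenzoin from 3,5-dimethoxyphenylacetic acid (30) and anisole (31) by Friedel–Crafts acylation.

## Roads not taken

**Alternative 1:** Both aryl–oxygen bonds of the two furans are cut at once. In the forward step a hindered lithium amide removes the ring A hydrogen between two bromines of a C2-symmetric dialkoxide, and two arynes formed in relay are captured by the two alkoxides to give the bis(dihydrobenzofuran) A1.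
- Merits: it uses the hidden C2 symmetry of the bis-furan, so four stereocentres come from one asymmetric reaction applied twice. The C–O bonds form at sp2 carbon, so no carbinol is ionised. In this respect it is cleaner than the acid closures of steps 16 and 23, which rely on trans-selective recapture of a benzylic cation. Closing the seven-membered ring afterwards onto either of two equivalent resorcinol rings is a regiochemically safe, biomimetic cation cyclisation.
- Weak points: the substrate is a hexasubstituted benzene with two bulky diarylethanol arms, two bromines and a CH2OSi group, so the crowded aryl–carbon bond that the chosen route makes once (step 21) must be made twice. Alkoxides of this type can fragment under strong base. After A1 the benzylic carbon still has to be homologated to Ca–Cb before the ring can close.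
- Comparison: on symmetry and possibly on step count this road is at least as good. The chosen plan sets against it a seven-membered ring closed in one step of a closely precedented reaction type on an achiral, easily made indanone, and two reductions whose catalyst antipode can be chosen independently.

**Alternative 2:** The ring A–Cc and Cd–O bonds are cut together. Zerovalent palladium inserts into a ring A carbon–iodine bond, adds 7-exo-dig to a tethered diarylalkyne and closes the furan by C–O reductive elimination, giving benzofuran A2.
- Merits: two rings form in one catalytic step, and Cb is already in place as a single enantiomer, set on an open chain. That is better than the substrate-controlled Cb of step 18. No protecting-group change is needed at Z3.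
- Weak points: in A2 both Cc and Cd are sp2. The trans-dihydrofuran must then be made by reducing a tetrasubstituted, electron-rich furan double bond under the control of a remote Cb; hydrogenation gives cis, and ionic reduction is not reliably controlled. Ring A of A2 has no handle at Z6 for the second furan. The large-ring carbopalladation competes with direct attack of the phenoxide on the alkyne.
- Comparison: the chosen plan keeps Cc sp3 and enolisable, which is what allows the dynamic resolution, and carries the Z6 bromine from the start.

**Alternative 3:** Four carbon–carbon bonds of ring B are cut. Irradiation of a cycloheptenyl diazoketone gives a vinylketene by Wolff rearrangement, which combines with a silyloxyalkyne ([2+2], four-electron opening, six-electron closure) to build ring B last, giving A3.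
- Merits: Cb, Cc and Cd are fixed on a non-aromatic seven-membered ring before aromatisation, and ring B cannot be attached the wrong way round.
- Weak points: the stereochemically dense cycloheptenyl precursor fused to a dihydrofuran is the real synthetic problem, and it costs more steps than the whole seven-membered ring of the chosen plan. Cc lies next to the ketene and can epimerise. The light-driven step comes late, on a substrate full of aryl ethers. The differentiated oxygens of ring B in A3 are of no use to the target, and Z6 again has no handle.
- Comparison: this road is better in having three stereocentres secured before ring B exists. The chosen plan sets against it ring B bought as a phenol and the carbon skeleton of the core reached ten steps from 1.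

Key step: step 10

Assumption: in steps 15 and 22 the (R,R)-TsDPEN catalyst is taken to give the (R)-carbinol (usual aryl-ketone model) and, by reducing the ketone epimer that holds the ring A aryl anti to the incoming hydride (Felkin–Anh), R at the adjoining methine; if the methine proves to be set in the opposite sense, the (S,S) catalyst is used in that step and nothing else changes, since the acid closure erases the carbinol configuration.

## Route

Step 1
Reactants: 1 methyl 2-(3,5-dihydroxyphenyl)acetate
Product: 2 methyl 2-[3,5-bis(methoxymethoxy)phenyl]acetate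
Conditions: MOMCl, i-Pr2NEt, CH2Cl2, 0 °C to rt
Reagents that add atoms: chloromethyl methyl ether, COCCl
Why: Phenol O-alkylation with an α-chloro ether; the acetals survive fluoride, hydride, Grignard and palladium steps and are later removed by the same acid that closes each furan.

Step 2
Reactants: 2 methyl 2-[3,5-bis(methoxymethoxy)phenyl]acetate
Product: 3 methyl 2-[2-bromo-3,5-bis(methoxymethoxy)phenyl]acetate
Conditions: NBS (1.0 equiv), MeCN, 0 °C
Reagents that add atoms: N-bromosuccinimide, O=C1CCC(=O)N1Br
Why: Electrophilic aromatic bromination goes para to one acetal oxygen and ortho to the CH2 rather than between the two oxygens, as is usual for 3,5-dialkoxyphenylacetates. The bromine marks Z6 for step 21 while ring A is still the only electron-rich ring, and leaves the carbenoid of step 6 a single ortho C–H.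

Step 3
Reactants: 3 methyl 2-[2-bromo-3,5-bis(methoxymethoxy)phenyl]acetate
Product: 4 2-[2-bromo-3,5-bis(methoxymethoxy)phenyl]acetic acid
Conditions: LiOH·H2O, THF/MeOH/H2O, rt; then cold 1 M HCl to pH 3
Reagents that add atoms: lithium hydroxide (hydroxide oxygen), [Li+].[OH-]
Why: Ester saponification; the acetals are stable to base and to a brief cold acidification.

Step 4
Reactants: 4 2-[2-bromo-3,5-bis(methoxymethoxy)phenyl]acetic acid
Product: 6 methyl 4-[2-bromo-3,5-bis(methoxymethoxy)phenyl]-3-oxobutanoate, via acyl imidazolide 5 (not isolated)
Conditions: CDI, THF, rt; then Mg(O2CCH2CO2Me)2, THF, 40 °C; cold 1 M HCl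
Reagents that add atoms: magnesium bis(methyl malonate), [Mg+2].COC(=O)CC(=O)[O-].COC(=O)CC(=O)[O-]
Why: Masamune–Brooks homologation: the magnesium enolate of the malonate half-ester is C-acylated by the acyl imidazolide and loses CO2 to give the β-keto ester.

Step 5
Reactants: 6 methyl 4-[2-bromo-3,5-bis(methoxymethoxy)phenyl]-3-oxobutanoate
Product: 7 methyl 4-[2-bromo-3,5-bis(methoxymethoxy)phenyl]-2-diazo-3-oxobutanoate
Conditions: 4-acetamidobenzenesulfonyl azide, Et3N, MeCN, 0 °C to rt
Reagents that add atoms: 4-acetamidobenzenesulfonyl azide, CC(=O)Nc1ccc(cc1)S(=O)(=O)N=[N+]=[N-]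
Why: Regitz diazo transfer to the doubly activated methylene; the benzylic CH2 next to only one carbonyl does not react.

Step 6
Reactants: 7 methyl 4-[2-bromo-3,5-bis(methoxymethoxy)phenyl]-2-diazo-3-oxobutanoate
Product: 8 methyl 4-bromo-5,7-bis(methoxymethoxy)-2-oxo-2,3-dihydro-1H-indene-1-carboxylate
Conditions: Rh2(OAc)4 (1 mol %), CH2Cl2, rt
Reagents that add atoms: none
Why: Rhodium-carbenoid aromatic substitution (formal aryl C–H insertion) closes the five-membered ring at the only free ortho carbon, which the acetal oxygens activate ortho and para. The product is largely enolised, so C1 is not a fixed stereocentre.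

Step 7
Reactants: 9 3,5-dimethoxyphenol
Product: 10 2-bromo-3,5-dimethoxyphenol
Conditions: NBS, CH2Cl2, −78 °C to rt
Reagents that add atoms: N-bromosuccinimide, O=C1CCC(=O)N1Br
Why: Electrophilic bromination of the phenol; low temperature in a non-polar solvent favours the ortho position, and any para isomer is removed by chromatography.

Step 8
Reactants: 10 2-bromo-3,5-dimethoxyphenol
Product: 11 (2-bromo-3,5-dimethoxyphenoxy)trimethylsilane
Conditions: (Me3Si)2NH, THF, 70 °C
Reagents that add atoms: hexamethyldisilazane, C[Si](C)(C)N[Si](C)(C)C
Why: O-silylation of the phenol with loss of ammonia; the product is used crude.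

Step 9
Reactants: 11 (2-bromo-3,5-dimethoxyphenoxy)trimethylsilane
Product: 14 3,5-dimethoxy-2-(trimethylsilyl)phenyl trifluoromethanesulfonate, via aryllithium 12 (not isolated), via lithium phenoxide 13 (not isolated)
Conditions: n-BuLi, THF, −78 °C; then Tf2O, −78 to 0 °C
Reagents that add atoms: trifluoromethanesulfonic anhydride, O=S(=O)(OS(=O)(=O)C(F)(F)F)C(F)(F)F
Why: Bromine–lithium exchange, anionic 1,3 O-to-C silyl shift (retro-Brook) to the ortho-silyl phenoxide, then O-triflation; this is the standard entry to ortho-silylaryl triflates.

Step 10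
Reactants: 8 methyl 4-bromo-5,7-bis(methoxymethoxy)-2-oxo-2,3-dihydro-1H-indene-1-carboxylate, 14 3,5-dimethoxy-2-(trimethylsilyl)phenyl trifluoromethanesulfonate
Product: 17 methyl 1-bromo-7,9-dimethoxy-2,4-bis(methoxymethoxy)-10-oxo-10,11-dihydro-5H-dibenzo[a,d][7]annulene-5-carboxylate (racemic at C5 = Cc), via aryne 15 (not isolated), via benzocyclobutenoxide 16 (not isolated)
Conditions: CsF (3 equiv), MeCN, 80 °C
Reagents that add atoms: none
Why: Fluoride removes the silyl group of 14 and triflate leaves, giving 3,5-dimethoxybenzyne 15; the enolate carbon C1 of 8 adds to the aryne carbon remote from the flanking methoxy (B6–Cc bond). The aryl anion so formed, ortho to that methoxy, adds to the ring ketone in a 4-exo-trig closure (B1–Cb bond) to give benzocyclobutenoxide 16. Retro-aldol cleavage of the old C1–C2 bond releases the four-ring strain and gives the ester enolate, so the seven-membered ring is closed by two-carbon ring expansion and not by direct cyclisation. The closest known reaction type is the aryne acyl-alkylation of cyclic β-keto esters, 2-oxoindane-1-carboxylates included. No stereocentre is controlled: Cc forms as a racemic, enolisable methine that step 15 fixes. The selectivity needed is the regiochemistry of aryne capture; the methoxy beside the triple bond secures it (the aryl anion forms ortho to oxygen), which places the ketone ortho and the ester methine meta to oxygen as ring B requires. C-arylation over O-arylation is expected for the soft, fully enolised β-keto ester, and the bromide and the acetals are inert to CsF.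

Step 11
Reactants: 17 methyl 1-bromo-7,9-dimethoxy-2,4-bis(methoxymethoxy)-10-oxo-10,11-dihydro-5H-dibenzo[a,d][7]annulene-5-carboxylate
Product: 18 methyl 1-bromo-7,9-dimethoxy-2,4-bis(methoxymethoxy)-10-(trifluoromethanesulfonyloxy)-5H-dibenzo[a,d][7]annulene-5-carboxylate (racemic)
Conditions: KN(SiMe3)2, THF, −78 °C; then PhNTf2, −78 to 0 °C
Reagents that add atoms: N-phenylbis(trifluoromethanesulfonimide), O=S(=O)(N(c1ccccc1)S(=O)(=O)C(F)(F)F)C(F)(F)F
Why: The ketone has α-hydrogens only on Ca, and its potassium enolate (more acidic and less hindered than the diarylacetate C–H) is O-sulfonylated. The enol triflate keeps Cb sp2, is inert to hydride, Grignard reagent and acid, and is too electron-poor to trap the Cd cation of step 16 across the ring.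

Step 12
Reactants: 18 methyl 1-bromo-7,9-dimethoxy-2,4-bis(methoxymethoxy)-10-(trifluoromethanesulfonyloxy)-5H-dibenzo[a,d][7]annulene-5-carboxylate
Product: 19 1-bromo-7,9-dimethoxy-2,4-bis(methoxymethoxy)-10-(trifluoromethanesulfonyloxy)-5H-dibenzo[a,d][7]annulene-5-carbaldehyde (racemic)
Conditions: i-Bu2AlH (1.1 equiv), CH2Cl2, −78 °C; aq. potassium sodium tartrate
Reagents that add atoms: none
Why: Partial reduction of a hindered ester; the tetrahedral aluminium hemiacetal persists at −78 °C and gives the aldehyde on work-up. The aldehyde is used at once because diarylacetaldehydes enolise and oxidise in air.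

Step 13
Reactants: 19 1-bromo-7,9-dimethoxy-2,4-bis(methoxymethoxy)-10-(trifluoromethanesulfonyloxy)-5H-dibenzo[a,d][7]annulene-5-carbaldehyde, 20 4-methoxyphenylmagnesium bromide
Product: 21 [1-bromo-7,9-dimethoxy-2,4-bis(methoxymethoxy)-10-(trifluoromethanesulfonyloxy)-5H-dibenzo[a,d][7]annulen-5-yl](4-methoxyphenyl)methanol (mixture of stereoisomers)
Conditions: THF, −78 to 0 °C; aq. NH4Cl
Reagents that add atoms: none
Why: Grignard 1,2-addition to the aldehyde, which at low temperature is faster than enolisation or attack at the sulfonate; the stereoisomers converge in step 14.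

Step 14
Reactants: 21 [1-bromo-7,9-dimethoxy-2,4-bis(methoxymethoxy)-10-(trifluoromethanesulfonyloxy)-5H-dibenzo[a,d][7]annulen-5-yl](4-methoxyphenyl)methanol
Product: 22 [1-bromo-7,9-dimethoxy-2,4-bis(methoxymethoxy)-10-(trifluoromethanesulfonyloxy)-5H-dibenzo[a,d][7]annulen-5-yl](4-methoxyphenyl)methanone (racemic, Cc labile)
Conditions: Dess–Martin periodinane, NaHCO3, CH2Cl2, 0 °C to rt
Reagents that add atoms: none
Why: Dess–Martin oxidation of the secondary benzylic alcohol under buffered, non-acidic conditions that spare the acetals and the enol triflate.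

Step 15
Reactants: 22 [1-bromo-7,9-dimethoxy-2,4-bis(methoxymethoxy)-10-(trifluoromethanesulfonyloxy)-5H-dibenzo[a,d][7]annulen-5-yl](4-methoxyphenyl)methanone
Product: 23 (R)-[(5R)-1-bromo-7,9-dimethoxy-2,4-bis(methoxymethoxy)-10-(trifluoromethanesulfonyloxy)-5H-dibenzo[a,d][7]annulen-5-yl](4-methoxyphenyl)methanol
Conditions: RuCl(p-cymene)[(R,R)-TsDPEN] (2 mol %), HCO2H/Et3N (5:2), DMF, 40 °C
Reagents that add atoms: none
Why: Noyori–Ikariya asymmetric transfer hydrogenation under dynamic kinetic resolution: Cc–H is doubly benzylic and α to the ketone, so the enantiomers interconvert through the enol while the catalyst reduces one of them. The (R,R) catalyst should give the (R)-carbinol by the usual aryl-ketone model and take the epimer that holds the ring A side anti to the incoming hydride (Felkin–Anh), which sets Cc as R; bromide, acetals and enol triflate are inert to the ruthenium hydride.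

Step 16
Reactants: 23 (R)-[(5R)-1-bromo-7,9-dimethoxy-2,4-bis(methoxymethoxy)-10-(trifluoromethanesulfonyloxy)-5H-dibenzo[a,d][7]annulen-5-yl](4-methoxyphenyl)methanol
Product: 25 tetracyclic enol triflate (Cc R, Cd R): inner trans-dihydrofuran closed between the Z3 oxygen and Cd (4-methoxyphenyl on Cd); free OH on Z1; Br on Z6, via bisphenol alcohol 24 (not isolated)
Conditions: HCl (1.25 M in MeOH), CH2Cl2, 0 °C to rt
Reagents that add atoms: none
Why: Acid removes both acetals and ionises the 4-methoxybenzylic alcohol; the cation is captured by the Z3 phenol to close the five-membered ring (SN1 etherification). The aryl on Cd settles trans to ring B on Cc, the kinetic and thermodynamic outcome for 2,3-diaryl-dihydrobenzofurans, while Cc, no longer next to a carbonyl, is untouched and the electron-poor enol triflate does not engage the cation.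

Step 17
Reactants: 25 tetracyclic enol triflate (Cc R, Cd R)
Product: 26 tetracyclic alkene (Cc R, Cd R) with Ca=Cb double bond (H on Cb); free OH on Z1; Br on Z6
Conditions: Pd(OAc)2 (5 mol %), PPh3 (10 mol %), HCO2H, n-Bu3N, DMF, 60 °C
Reagents that add atoms: none
Why: Palladium-catalysed formate reduction of an enol triflate (oxidative addition, formate exchange, loss of CO2, C–H reductive elimination). The vinyl triflate reacts far faster than the electron-rich, doubly ortho-substituted aryl bromide, and the electron-rich alkene is released only now that no cation can form at Cd.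

Step 18
Reactants: 26 tetracyclic alkene (Cc R, Cd R), 27 1,3-dimethoxybenzene
Product: 28 pentacyclic bromophenol (Cb R, Cc R, Cd R): 2,4-dimethoxyphenyl on Cb; Ca now CH2
Conditions: 27 (20 equiv), Bi(OTf)3 (5 mol %), CH2Cl2, 0 °C to rt
Reagents that add atoms: none
Why: Friedel–Crafts hydroarylation: protonation at Ca gives the Cb cation, stabilised by the ortho and para methoxy groups of ring B, and 27 attacks through C4 to give the 2,4-dimethoxyphenyl group. With the inner furan closed, Cd lies near the plane of ring A, Cc–H is axial on the convex face of the boat-shaped ring and ring A screens the concave face, so the arene should enter cis to Cc–H, which is R at Cb; the large excess of 27 outruns self-alkylation by the free phenol ring.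

Step 19
Reactants: 28 pentacyclic bromophenol (Cb R, Cc R, Cd R)
Product: 29 pentacyclic bromide with a methoxymethyl ether on the Z1 oxygen (Cb R, Cc R, Cd R)
Conditions: MOMCl, i-Pr2NEt, CH2Cl2, 0 °C to rt
Reagents that add atoms: chloromethyl methyl ether, COCCl
Why: O-alkylation of the single phenol; the acetal keeps the phenoxide out of the palladium step and is removed by the acid of step 23.

Step 20
Reactants: 30 2-(3,5-dimethoxyphenyl)acetic acid, 31 anisole
Product: 33 2-(3,5-dimethoxyphenyl)-1-(4-methoxyphenyl)ethan-1-one, via acid chloride 32 (not isolated)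
Conditions: (COCl)2, DMF (cat.), CH2Cl2, rt; then 31 (5 equiv), AlCl3, CH2Cl2, 0 °C
Reagents that add atoms: none
Why: Acid chloride formation and para-selective Friedel–Crafts acylation of anisole; excess anisole and low temperature suppress acylation of the dimethoxyphenyl ring of the reagent itself.

Step 21
Reactants: 29 pentacyclic bromide with a methoxymethyl ether on the Z1 oxygen, 33 2-(3,5-dimethoxyphenyl)-1-(4-methoxyphenyl)ethan-1-one
Product: 34 ketone with Z6–CH(3,5-dimethoxyphenyl)–C(=O)(4-methoxyphenyl) (Cb R, Cc R, Cd R; epimers at Ce)
Conditions: 33 (2 equiv), Pd2(dba)3 (2.5 mol %), XPhos (10 mol %), K3PO4, toluene, 100 °C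
Reagents that add atoms: none
Why: Palladium-catalysed α-arylation of a ketone enolate (zerovalent palladium inserts into the C–Br bond, the potassium enolate of 33 displaces bromide, C–C reductive elimination); a bulky biaryl phosphine is chosen for the doubly ortho-substituted bromide and the mild phosphate base spares the dihydrofuran. The more acidic product stays as its enolate, which stops a second arylation; the Ce epimers converge in step 22.

Step 22
Reactants: 34 ketone with Z6–CH(3,5-dimethoxyphenyl)–C(=O)(4-methoxyphenyl)
Product: 35 alcohol with Z6–CH(3,5-dimethoxyphenyl)–CH(OH)(4-methoxyphenyl) (Cb R, Cc R, Cd R, Ce R, Cf R)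
Conditions: RuCl(p-cymene)[(R,R)-TsDPEN] (2 mol %), HCO2H/Et3N (5:2), DMF, 40 °C
Reagents that add atoms: none
Why: The same transfer hydrogenation: Ce–H is doubly benzylic and α to the ketone, so its epimers equilibrate while one is reduced. The catalyst meets the same local arrangement as in step 15 (ring A aryl as the large α-group) and should give Cf (R) and Ce (R) whatever the distant inner centres are.

Step 23
Reactants: 35 alcohol with Z6–CH(3,5-dimethoxyphenyl)–CH(OH)(4-methoxyphenyl)
Product: 37 octamethyl ether of the target (Cb R, Cc R, Cd R, Ce R, Cf R), via phenol alcohol 36 (not isolated)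
Conditions: HCl (1.25 M in MeOH), CH2Cl2, 0 °C to rt
Reagents that add atoms: none
Why: Acetal cleavage and SN1 closure of the Z1 phenol on the 4-methoxybenzylic cation, as in step 16; Cf forms trans to the 3,5-dimethoxyphenyl group on Ce. The inner furan, should it open reversibly, re-closes to the same trans isomer.

Step 24
Reactants: 37 octamethyl ether of the target
Product: 38 CNP0154047.1 (Cb R, Cc R, Cd R, Ce R, Cf R)
Conditions: BBr3 (20 equiv), CH2Cl2, −78 °C to rt; then MeOH, H2O
Reagents that add atoms: none
Why: Lewis-acid cleavage of the eight aryl methyl ethers (aryloxyborane formation, bromide attack at methyl). The methines Cb, Cc and Ce carry no leaving group, and a dihydrofuran that opens at its benzylic C–O bond re-closes to the trans isomer dictated by the untouched Cc or Ce.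

## Compound list

1 | methyl 2-(3,5-dihydroxyphenyl)acetate | COC(=O)Cc1cc(O)cc(O)c1 | starting material
2 | methyl 2-[3,5-bis(methoxymethoxy)phenyl]acetate | COCOc1cc(CC(=O)OC)cc(OCOC)c1 | intermediate
3 | methyl 2-[2-bromo-3,5-bis(methoxymethoxy)phenyl]acetate | COCOc1cc(CC(=O)OC)c(Br)c(OCOC)c1 | intermediate
4 | 2-[2-bromo-3,5-bis(methoxymethoxy)phenyl]acetic acid | COCOc1cc(CC(=O)O)c(Br)c(OCOC)c1 | intermediate
5 | 2-[2-bromo-3,5-bis(methoxymethoxy)phenyl]-1-(imidazol-1-yl)ethan-1-one (acyl imidazolide, not isolated) | COCOc1cc(CC(=O)n2ccnc2)c(Br)c(OCOC)c1 | intermediate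
6 | methyl 4-[2-bromo-3,5-bis(methoxymethoxy)phenyl]-3-oxobutanoate | COCOc1cc(CC(=O)CC(=O)OC)c(Br)c(OCOC)c1 | intermediate
7 | methyl 4-[2-bromo-3,5-bis(methoxymethoxy)phenyl]-2-diazo-3-oxobutanoate | COCOc1cc(CC(=O)C(=[N+]=[N-])C(=O)OC)c(Br)c(OCOC)c1 | intermediate
8 | methyl 4-bromo-5,7-bis(methoxymethoxy)-2-oxo-2,3-dihydro-1H-indene-1-carboxylate (enolisable, no fixed stereocentre) | COCOc1cc(OCOC)c2c(c1Br)CC(=O)C2C(=O)OC | intermediate
9 | 3,5-dimethoxyphenol | COc1cc(O)cc(OC)c1 | starting material
10 | 2-bromo-3,5-dimethoxyphenol | COc1cc(O)c(Br)c(OC)c1 | intermediate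
11 | (2-bromo-3,5-dimethoxyphenoxy)trimethylsilane | COc1cc(O[Si](C)(C)C)c(Br)c(OC)c1 | intermediate
12 | [2,4-dimethoxy-6-(trimethylsilyloxy)phenyl]lithium (not isolated) | [Li]c1c(O[Si](C)(C)C)cc(OC)cc1OC | intermediate
13 | lithium 3,5-dimethoxy-2-(trimethylsilyl)phenoxide (not isolated) | [Li+].[O-]c1cc(OC)cc(OC)c1[Si](C)(C)C | intermediate
14 | 3,5-dimethoxy-2-(trimethylsilyl)phenyl trifluoromethanesulfonate | COc1cc(OC)c([Si](C)(C)C)c(OS(=O)(=O)C(F)(F)F)c1 | intermediate
15 | 3,5-dimethoxybenzyne (1,2-didehydro-3,5-dimethoxybenzene, not isolated) | COC1=CC(OC)=CC#C1 | intermediate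
16 | cesium benzocyclobutenoxide: cyclobutene fused across C1–C2 of the indane, O− on old C2, ester on old C1 (not isolated; racemic) | [Cs+].COCOc1cc(OCOC)c2c(c1Br)CC1([O-])c3c(OC)cc(OC)cc3C21C(=O)OC | intermediate
17 | methyl 1-bromo-7,9-dimethoxy-2,4-bis(methoxymethoxy)-10-oxo-10,11-dihydro-5H-dibenzo[a,d][7]annulene-5-carboxylate (racemic at C5 = Cc) | COCOc1cc(OCOC)c2c(c1Br)CC(=O)c1c(OC)cc(OC)cc1C2C(=O)OC | intermediate
18 | methyl 1-bromo-7,9-dimethoxy-2,4-bis(methoxymethoxy)-10-(trifluoromethanesulfonyloxy)-5H-dibenzo[a,d][7]annulene-5-carboxylate (racemic) | COCOc1cc(OCOC)c2c(c1Br)C=C(OS(=O)(=O)C(F)(F)F)c1c(OC)cc(OC)cc1C2C(=O)OC | intermediate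
19 | 1-bromo-7,9-dimethoxy-2,4-bis(methoxymethoxy)-10-(trifluoromethanesulfonyloxy)-5H-dibenzo[a,d][7]annulene-5-carbaldehyde (racemic) | COCOc1cc(OCOC)c2c(c1Br)C=C(OS(=O)(=O)C(F)(F)F)c1c(OC)cc(OC)cc1C2C=O | intermediate
20 | 4-methoxyphenylmagnesium bromide | COc1ccc([Mg]Br)cc1 | starting material
21 | [1-bromo-7,9-dimethoxy-2,4-bis(methoxymethoxy)-10-(trifluoromethanesulfonyloxy)-5H-dibenzo[a,d][7]annulen-5-yl](4-methoxyphenyl)methanol (mixture of stereoisomers) | COCOc1cc(OCOC)c2c(c1Br)C=C(OS(=O)(=O)C(F)(F)F)c1c(OC)cc(OC)cc1C2C(O)c1ccc(OC)cc1 | intermediate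
22 | [1-bromo-7,9-dimethoxy-2,4-bis(methoxymethoxy)-10-(trifluoromethanesulfonyloxy)-5H-dibenzo[a,d][7]annulen-5-yl](4-methoxyphenyl)methanone (racemic, Cc labile) | COCOc1cc(OCOC)c2c(c1Br)C=C(OS(=O)(=O)C(F)(F)F)c1c(OC)cc(OC)cc1C2C(=O)c1ccc(OC)cc1 | intermediate
23 | (R)-[(5R)-1-bromo-7,9-dimethoxy-2,4-bis(methoxymethoxy)-10-(trifluoromethanesulfonyloxy)-5H-dibenzo[a,d][7]annulen-5-yl](4-methoxyphenyl)methanol (Cc R, Cd R) | COCOc1cc(OCOC)c2c(c1Br)C=C(OS(=O)(=O)C(F)(F)F)c1c(OC)cc(OC)cc1[C@H]2[C@@H](O)c1ccc(OC)cc1 | intermediate
24 | bisphenol alcohol: 23 with both acetals removed (Cc R, Cd R; not isolated) | Oc1cc(O)c2c(c1Br)C=C(OS(=O)(=O)C(F)(F)F)c1c(OC)cc(OC)cc1[C@H]2[C@@H](O)c1ccc(OC)cc1 | intermediate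
25 | tetracyclic enol triflate (Cc R, Cd R): inner trans-dihydrofuran (Z3–O–Cd, 4-methoxyphenyl on Cd) fused to the dibenzocycloheptene; OH on Z1, Br on Z6, OTf on Cb, OMe on B2 and B4 | Oc1cc2c3c(c1Br)C=C(OS(=O)(=O)C(F)(F)F)c1c(OC)cc(OC)cc1[C@H]3[C@H](c1ccc(OC)cc1)O2 | intermediate
26 | tetracyclic alkene (Cc R, Cd R): as 25 with H in place of OTf on Cb | Oc1cc2c3c(c1Br)C=Cc1c(OC)cc(OC)cc1[C@H]3[C@H](c1ccc(OC)cc1)O2 | intermediate
27 | 1,3-dimethoxybenzene | COc1cccc(OC)c1 | starting material
28 | pentacyclic bromophenol (Cb R, Cc R, Cd R): as 26 with Ca = CH2 and 2,4-dimethoxyphenyl on Cb | Oc1cc2c3c(c1Br)C[C@H](c1ccc(OC)cc1OC)c1c(OC)cc(OC)cc1[C@H]3[C@H](c1ccc(OC)cc1)O2 | intermediate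
29 | methoxymethyl ether of 28 at the Z1 oxygen (Cb R, Cc R, Cd R) | COCOc1cc2c3c(c1Br)C[C@H](c1ccc(OC)cc1OC)c1c(OC)cc(OC)cc1[C@H]3[C@H](c1ccc(OC)cc1)O2 | intermediate
30 | 2-(3,5-dimethoxyphenyl)acetic acid | COc1cc(CC(=O)O)cc(OC)c1 | starting material
31 | anisole | COc1ccccc1 | starting material
32 | 2-(3,5-dimethoxyphenyl)acetyl chloride (not isolated) | COc1cc(CC(=O)Cl)cc(OC)c1 | intermediate
33 | 2-(3,5-dimethoxyphenyl)-1-(4-methoxyphenyl)ethan-1-one | COc1ccc(C(=O)Cc2cc(OC)cc(OC)c2)cc1 | intermediate
34 | ketone: 29 with Br replaced by CH(3,5-dimethoxyphenyl)–C(=O)(4-methoxyphenyl) (Cb R, Cc R, Cd R; epimers at Ce) | COCOc1cc2c3c(c1C(C(=O)c1ccc(OC)cc1)c1cc(OC)cc(OC)c1)C[C@H](c1ccc(OC)cc1OC)c1c(OC)cc(OC)cc1[C@H]3[C@H](c1ccc(OC)cc1)O2 | intermediate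
35 | alcohol: 34 reduced to CH(3,5-dimethoxyphenyl)–CH(OH)(4-methoxyphenyl) (Cb R, Cc R, Cd R, Ce R, Cf R) | COCOc1cc2c3c(c1[C@H]([C@@H](O)c1ccc(OC)cc1)c1cc(OC)cc(OC)c1)C[C@H](c1ccc(OC)cc1OC)c1c(OC)cc(OC)cc1[C@H]3[C@H](c1ccc(OC)cc1)O2 | intermediate
36 | phenol alcohol: 35 with the acetal removed (not isolated) | Oc1cc2c3c(c1[C@H]([C@@H](O)c1ccc(OC)cc1)c1cc(OC)cc(OC)c1)C[C@H](c1ccc(OC)cc1OC)c1c(OC)cc(OC)cc1[C@H]3[C@H](c1ccc(OC)cc1)O2 | intermediate
37 | octamethyl ether of the target (all eight phenols as OMe; Cb R, Cc R, Cd R, Ce R, Cf R) | COc1ccc([C@@H]2Oc3cc4c5c(c3[C@H]2c2cc(OC)cc(OC)c2)C[C@H](c2ccc(OC)cc2OC)c2c(OC)cc(OC)cc2[C@H]5[C@H](c2ccc(OC)cc2)O4)cc1 | intermediate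
38 | CNP0154047.1 (Cb R, Cc R, Cd R, Ce R, Cf R) | Oc1ccc([C@@H]2Oc3cc4c5c(c3[C@H]2c2cc(O)cc(O)c2)C[C@H](c2ccc(O)cc2O)c2c(O)cc(O)cc2[C@H]5[C@H](c2ccc(O)cc2)O4)cc1 | target

## Step count and least certain steps

Total: 24 steps. Longest linear sequence: 20 steps (steps 1–6, 10–19 and 21–24); steps 7–9 (aryne precursor) and step 20 (deoxybenzoin) are side branches.

**Step 10 (key step).** The likeliest failure is quenching of the aryl anion before it adds to the ring ketone: C1 of 8 is crowded by the neighbouring acetal oxygen, and the enolised substrate is itself a proton source, so plain C-arylation without ring expansion may compete. Loss of aryne by self-reaction is the second drain. Fallback: from 8, ring B is brought in as an aryl cation equivalent and the seven-membered ring is closed by acylation. (3,5-Dimethoxyphenyl)lead triacetate F1, made from the boronic acid and Pb(OAc)4, arylates C1 (Pinhey arylation, pyridine, CHCl3, 40 °C) to the quaternary keto ester F2. Aqueous KOH at 0 °C to rt cleaves this non-enolisable β-keto ester (retro-Claisen) to the seco acid F3. Trifluoroacetic anhydride in CH2Cl2 at 0 °C then closes the ketone onto either of the two equivalent ortho positions of the 3,5-dimethoxyphenyl ring (Friedel–Crafts acylation), which returns to 17.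

**Step 15.** Enolisation of the ring methine may be slower than hydride transfer, because the enol places an exocyclic double bond on a tub-shaped ring. The dynamic process would then fall back to a simple kinetic resolution with eroding enantiomeric purity, or the catalyst may prefer the other epimer. Fallback: from 21, without oxidation, the racemic alcohol mixture is closed directly with methanolic HCl to racemic 25. This is resolved by preparative chromatography on a chiral stationary phase; the unwanted enantiomer of 25, F4, is set aside and 25 re-enters at step 17.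

**Step 18.** Entry of the arene on the concave face, or weak facial discrimination, would give the Cb epimer; acid-induced opening of the inner furan with capture by the excess arene is the second risk. Fallback: from 25 the polarity at Cb is inverted. Suzuki coupling of the enol triflate with 2,4-dimethoxyphenylboronic acid (Pd(PPh3)4, K3PO4, dioxane/H2O, 70 °C) gives the triaryl alkene F5. Hydrogenation with the homogeneous catalyst [Ir(cod)(PCy3)(py)]PF6, which spares the aryl bromide, then delivers hydrogen to whichever face is open. That is the face the arene would have taken, so the aryl ends on the other face and the opposite Cb epimer results. This returns to 28.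

**Step 21.** Oxidative addition and C–C reductive elimination at a bromide flanked by an acetal oxygen and the ring CH2 may be too slow, and protodebromination would then dominate. Fallback: from 29, bromine–lithium exchange (t-BuLi, THF, −78 °C) gives the aryllithium. It is added to 1-(3,5-dimethoxyphenyl)-2-(4-methoxyphenyl)ethane-1,2-dione F6 (from 33 with SeO2), at the carbonyl that the para-methoxy group does not deactivate, to give the tertiary α-hydroxy ketone F7. SmI2 in THF/MeOH at −78 °C removes the α-hydroxyl and returns to 34.

**Step 22.** The catalyst's preference for one Ce epimer may be blunted by the crowded surroundings of the ketone (ring CH2 and acetal on either side), giving incomplete diastereocontrol. Fallback: from 34, NaBH4 gives the alcohol as a mixture of Ce/Cf stereoisomers F8. Methanolic HCl closes it to 37 together with the (Ce S, Cf S) diastereomer F9. Because the inner centres are fixed, these are diastereomers and are separated by chromatography, returning at 37.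

## Further compounds

F1 | step 10 | (3,5-dimethoxyphenyl)lead triacetate | COc1cc(OC)cc([Pb](OC(C)=O)(OC(C)=O)OC(C)=O)c1
F2 | step 10 | methyl 4-bromo-1-(3,5-dimethoxyphenyl)-5,7-bis(methoxymethoxy)-2-oxo-2,3-dihydro-1H-indene-1-carboxylate (racemic) | COCOc1cc(OCOC)c2c(c1Br)CC(=O)C2(C(=O)OC)c1cc(OC)cc(OC)c1
F3 | step 10 | 2-[2-bromo-6-[1-(3,5-dimethoxyphenyl)-2-methoxy-2-oxoethyl]-3,5-bis(methoxymethoxy)phenyl]acetic acid (racemic) | COCOc1cc(OCOC)c(C(C(=O)OC)c2cc(OC)cc(OC)c2)c(CC(=O)O)c1Br
F4 | step 15 | enantiomer of 25 (Cc S, Cd S) | Oc1cc2c3c(c1Br)C=C(OS(=O)(=O)C(F)(F)F)c1c(OC)cc(OC)cc1[C@@H]3[C@@H](c1ccc(OC)cc1)O2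
F5 | step 18 | tetracyclic triaryl alkene: 25 with 2,4-dimethoxyphenyl in place of OTf on Cb (Cc R, Cd R) | Oc1cc2c3c(c1Br)C=C(c1ccc(OC)cc1OC)c1c(OC)cc(OC)cc1[C@H]3[C@H](c1ccc(OC)cc1)O2
F6 | step 21 | 1-(3,5-dimethoxyphenyl)-2-(4-methoxyphenyl)ethane-1,2-dione | COc1ccc(C(=O)C(=O)c2cc(OC)cc(OC)c2)cc1
F7 | step 21 | α-hydroxy ketone: 34 with OH on Ce (Cb R, Cc R, Cd R; epimers at Ce) | COCOc1cc2c3c(c1C(O)(C(=O)c1ccc(OC)cc1)c1cc(OC)cc(OC)c1)C[C@H](c1ccc(OC)cc1OC)c1c(OC)cc(OC)cc1[C@H]3[C@H](c1ccc(OC)cc1)O2
F8 | step 22 | alcohol of 34 as a mixture of Ce/Cf stereoisomers (Cb R, Cc R, Cd R) | COCOc1cc2c3c(c1C(C(O)c1ccc(OC)cc1)c1cc(OC)cc(OC)c1)C[C@H](c1ccc(OC)cc1OC)c1c(OC)cc(OC)cc1[C@H]3[C@H](c1ccc(OC)cc1)O2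
F9 | step 22 | diastereomer of 37 with the outer furan inverted (Cb R, Cc R, Cd R, Ce S, Cf S) | COc1ccc([C@H]2Oc3cc4c5c(c3[C@@H]2c2cc(OC)cc(OC)c2)C[C@H](c2ccc(OC)cc2OC)c2c(OC)cc(OC)cc2[C@H]5[C@H](c2ccc(OC)cc2)O4)cc1
A1 | alternative 1 | C2-symmetric bis(trans-dihydrobenzofuran) with a ring A silyloxymethyl group | COc1ccc([C@@H]2Oc3cc4O[C@@H](c5ccc(OC)cc5)[C@H](c5cc(OC)cc(OC)c5)c4c(CO[Si](C)(C)C(C)(C)C)c3[C@H]2c2cc(OC)cc(OC)c2)cc1
A2 | alternative 2 | tetracyclic 2-(4-methoxyphenyl)benzofuran fused to the seven-membered ring | COc1cc2oc(-c3ccc(OC)cc3)c3c2c(c1)C[C@H](c1ccc(OC)cc1OC)c1c(OC)cc(OC)cc1-3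
A3 | alternative 3 | tetracyclic core with ring B as a mono-silylated resorcinol | COc1cc2c3c(c1)C[C@H](c1ccc(OC)cc1OC)c1c(O)cc(O[Si](C(C)C)(C(C)C)C(C)C)cc1[C@H]3[C@H](c1ccc(OC)cc1)O2
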